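**Retrosynthetic overview**
1. Target ⇒ cochliodinol: one of its two vinylogous-acid C–OH groups is exchanged for C–OOH in the last step.
2. Cochliodinol ⇒ both indole C3–quinone bonds cut at once: two 5-prenylindoles (C3 nucleophiles) plus 2,5-dihydroxy-1,4-benzoquinone whose two normally nucleophilic enol carbons are made electrophilic (enolonium equivalents) as a bis(phenyliodonium) ylide.
3. Bis-ylide ⇒ 2,5-dihydroxy-1,4-benzoquinone + PhI(OAc)2; 5-prenylindole ⇒ 5-bromoindole + prenyl bromide.
4. Ring order: no ring is built; both indole rings and the quinone ring are bought intact and are only joined (C–C) and adjusted (C–O).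

Assumption: the target has no stereocentre and no stereogenic double bond (each prenyl olefin carries two identical methyl groups), so it is achiral and the "single enantiomer" is simply the one compound drawn.

**Step 1**
Reactants: 1 5-bromo-1H-indole; 2 prenyl bromide (1-bromo-3-methylbut-2-ene)
Product: 6 5-(3-methylbut-2-en-1-yl)-1H-indole (5-prenylindole), via potassium 5-bromoindol-1-ide 3 (not isolated), via potassium 5-lithioindol-1-ide 4 (not isolated), via potassium 5-prenylindol-1-ide 5 (not isolated)
Conditions: KH (1.1 equiv), THF, 0 °C; t-BuLi (2.1 equiv), −78 °C; 2 (1.05 equiv), −78 → −30 °C; then H2O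
Reagents that add atoms: prenyl bromide (2), CC(C)=CCBr
Why: KH first converts N–H into the potassium indolide so that t-BuLi performs clean bromine–lithium exchange at C5 (the second equivalent destroys the t-BuBr formed), and the aryllithium, far more nucleophilic than the delocalised indolide nitrogen at −78 °C, displaces bromide at the unhindered CH2 of prenyl bromide (halogen–metal exchange followed by SN2 alkylation, giving the linear prenyl group; no stereocentre is formed).

**Step 2**
Reactants: 7 2,5-dihydroxy-1,4-benzoquinone; 8 (diacetoxyiodo)benzene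
Product: 10 bis(phenyliodonium) ylide of 7 [3,6-dioxo-2,5-bis(phenyliodonio)cyclohexa-1,4-diene-1,4-diolate], via mono(phenyliodonium) ylide 9 (not isolated)
Conditions: PhI(OAc)2 (2.1 equiv), MeOH, 0 °C → rt, dark; filter the precipitate, wash with cold MeOH and Et2O, use fresh
Reagents that add atoms: (diacetoxyiodo)benzene (8), CC(=O)OI(OC(C)=O)c1ccccc1
Why: Each C–H carbon of 7 is the α-carbon of a vinylogous acid (cyclic 1,3-dicarbonyl-type enol) and attacks the electrophilic trivalent iodine of PhI(OAc)2 with loss of two molecules of acetic acid per site (iodonium ylide formation by ligand exchange), which turns both nucleophilic enol carbons into masked electrophilic carbons and gives a zwitterion that precipitates; no stereocentre is formed.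

**Step 3**
Reactants: 10 bis(phenyliodonium) ylide (1 equiv); 6 5-prenylindole (2.2 equiv)
Product: 12 cochliodinol [2,5-dihydroxy-3,6-bis[5-(3-methylbut-2-en-1-yl)-1H-indol-3-yl]cyclohexa-2,5-diene-1,4-dione], via mono-indolyl iodonium ylide 11 (not isolated)
Conditions: BF3·OEt2 (20 mol %), CH2Cl2, −20 °C → rt, dark, Ar
Reagents that add atoms: none
Why: Proposed new method: BF3 binds an ylide oxygen and unmasks an alkenyl(phenyl)iodonium in which the enol carbon of the hydroxyquinone is an electrophile (enolonium equivalent), indole C3 (much more nucleophilic than N1 or the trisubstituted prenyl olefin) adds to that carbon, and expulsion of iodobenzene with proton transfer to oxygen forges the indole–quinone bond, the sequence repeating at the second iodonio carbon, while the low temperature and the absence of Cu or Rh carbene catalysts hold back Wolff-type ring contraction and cyclopropanation; the closest known reaction type is the Lewis-acid-promoted C3-arylation of indoles by the phenyliodonium ylide of 2-hydroxy-1,4-naphthoquinone, and no stereocentre is formed.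

**Step 4**
Reactants: 12 cochliodinol; 13 urea–hydrogen peroxide
Product: 14 hydroperoxycochliodinol [2-hydroperoxy-5-hydroxy-3,6-bis[5-(3-methylbut-2-en-1-yl)-1H-indol-3-yl]cyclohexa-2,5-diene-1,4-dione]
Conditions: 13 (5 equiv), camphor-10-sulfonic acid (10 mol %), THF, 0 °C → rt, dark; stopped at about 40% conversion, unreacted 12 recovered and recycled
Reagents that add atoms: urea–hydrogen peroxide (13), NC(N)=O.OO (only the H2O2 part, OO, is incorporated)
Why: Proposed new method: each C–OH of 12 is a vinylogous carboxylic acid, so acid-catalysed addition of H2O2 (an α-effect nucleophile) to the protonated enol carbon and loss of water exchanges OH for OOH, and partial conversion keeps the exchange at one site, while indole, quinone and trisubstituted olefin should not be attacked by H2O2 under mild acid; the closest known reaction types are the acid-catalysed conversion of 2,5-dihydroxy-3,6-diaryl-1,4-benzoquinones into their methyl ethers in MeOH (vinylogous Fischer esterification) and the acid-catalysed equilibration of carboxylic acids with H2O2 to peroxy acids, and no stereocentre is formed.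

**Compound list**
1 | 5-bromo-1H-indole | Brc1ccc2[nH]ccc2c1 | starting material
2 | prenyl bromide (1-bromo-3-methylbut-2-ene) | CC(C)=CCBr | starting material
3 | potassium 5-bromoindol-1-ide | [K+].Brc1ccc2[n-]ccc2c1 | intermediate
4 | potassium 5-lithioindol-1-ide | [K+].[Li]c1ccc2[n-]ccc2c1 | intermediate
5 | potassium 5-prenylindol-1-ide | [K+].CC(C)=CCc1ccc2[n-]ccc2c1 | intermediate
6 | 5-(3-methylbut-2-en-1-yl)-1H-indole (5-prenylindole) | CC(C)=CCc1ccc2[nH]ccc2c1 | intermediate
7 | 2,5-dihydroxy-1,4-benzoquinone | O=C1C=C(O)C(=O)C=C1O | starting material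
8 | (diacetoxyiodo)benzene | CC(=O)OI(OC(C)=O)c1ccccc1 | starting material
9 | mono(phenyliodonium) ylide, 4-hydroxy-3,6-dioxo-2-(phenyliodonio)cyclohexa-1,4-dien-1-olate | O=C1C([O-])=C([I+]c2ccccc2)C(=O)C(O)=C1 | intermediate
10 | bis(phenyliodonium) ylide, 3,6-dioxo-2,5-bis(phenyliodonio)cyclohexa-1,4-diene-1,4-diolate | O=C1C([O-])=C([I+]c2ccccc2)C(=O)C([O-])=C1[I+]c3ccccc3 | intermediate
11 | mono-indolyl iodonium ylide, 4-hydroxy-5-[5-(3-methylbut-2-en-1-yl)-1H-indol-3-yl]-3,6-dioxo-2-(phenyliodonio)cyclohexa-1,4-dien-1-olate | O=C1C([O-])=C([I+]c2ccccc2)C(=O)C(O)=C1c1c[nH]c2ccc(CC=C(C)C)cc12 | intermediate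
12 | cochliodinol, 2,5-dihydroxy-3,6-bis[5-(3-methylbut-2-en-1-yl)-1H-indol-3-yl]cyclohexa-2,5-diene-1,4-dione | CC(C)=CCc1ccc2[nH]cc(C3=C(O)C(=O)C(c4c[nH]c5ccc(CC=C(C)C)cc45)=C(O)C3=O)c2c1 | intermediate
13 | urea–hydrogen peroxide (1:1 adduct) | NC(N)=O.OO | starting material
14 | hydroperoxycochliodinol, 2-hydroperoxy-5-hydroxy-3,6-bis[5-(3-methylbut-2-en-1-yl)-1H-indol-3-yl]cyclohexa-2,5-diene-1,4-dione (achiral) | CC(C)=CCc1ccc2[nH]cc(C3=C(O)C(=O)C(c4c[nH]c5ccc(CC=C(C)C)cc45)=C(OO)C3=O)c2c1 | target

**Step count and risk**
Total steps: 4. Longest linear sequence: 3 steps (1 → 6 → 12 → 14); the ylide branch (7 → 10) is one step.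

The three steps most likely to fail, most risky first:

Step 3 (double coupling). The bis-ylide 10 is sparingly soluble. Iodonium ylides of hydroxyquinones can also lose iodobenzene by ring contraction or oxidise the indole, and two couplings in a row must both succeed. The fallback sets out from 6 and uses the quinone as an ordinary electrophile. Two equivalents of 6 are stirred with tetrabromo-1,4-benzoquinone (bromanil) and Cs2CO3 in MeCN at rt. The first addition–elimination gives 2,3,5-tribromo-6-[5-(3-methylbut-2-en-1-yl)-1H-indol-3-yl]cyclohexa-2,5-diene-1,4-dione F1, which is not isolated. It takes up the second indole at the para position to give 2,5-dibromo-3,6-bis[5-(3-methylbut-2-en-1-yl)-1H-indol-3-yl]cyclohexa-2,5-diene-1,4-dione F2, which is isolated. Heating F2 with 10% aqueous NaOH in MeOH hydrolyses the two vinylogous acyl bromides through 2-bromo-5-hydroxy-3,6-bis[5-(3-methylbut-2-en-1-yl)-1H-indol-3-yl]cyclohexa-2,5-diene-1,4-dione F3, formed in the flask. Acidification with HCl returns to the route at 12.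

Step 4 (OH to OOH exchange). The exchange is an equilibrium and statistical, so the bis-hydroperoxide and recovered 12 accompany the product. Acidic H2O2 may also attack the prenyl olefins or the indole C2–C3 bond. The fallback sets out from 12 and replaces the acid-catalysed exchange by a base-mediated substitution on an activated derivative. Brief treatment of 12 with MeOH and H2SO4 (cat.) at 40 °C gives 2-hydroxy-5-methoxy-3,6-bis[5-(3-methylbut-2-en-1-yl)-1H-indol-3-yl]cyclohexa-2,5-diene-1,4-dione F4. Its methoxy group is then displaced by hydroperoxide anion (30% H2O2, LiOH, THF–H2O, 0 °C, addition–elimination at the vinylogous ester carbon). Careful acidification returns to the route at 14.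

Step 1 (prenylation). N-prenylation of the indolide, SN2′ attack giving the reverse-prenyl isomer, and bromine–lithium exchange with prenyl bromide followed by Wurtz-type coupling can all erode the yield. The fallback sets out from 1 and inverts the roles of the partners under palladium catalysis. Miyaura borylation of 1 (B2pin2, PdCl2(dppf) with dppf = 1,1'-bis(diphenylphosphino)ferrocene, KOAc, dioxane, 90 °C) gives 5-(4,4,5,5-tetramethyl-1,3,2-dioxaborolan-2-yl)-1H-indole F5. Suzuki–Miyaura allylation of F5 with 2 (Pd(PPh3)4, K2CO3, THF–H2O, 60 °C) proceeds through a π-prenyl palladium intermediate that couples at its less hindered terminus, and returns to the route at 6.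

**Further compounds**
F1 | step 3 | 2,3,5-tribromo-6-[5-(3-methylbut-2-en-1-yl)-1H-indol-3-yl]cyclohexa-2,5-diene-1,4-dione | CC(C)=CCc1ccc2[nH]cc(C3=C(Br)C(=O)C(Br)=C(Br)C3=O)c2c1
F2 | step 3 | 2,5-dibromo-3,6-bis[5-(3-methylbut-2-en-1-yl)-1H-indol-3-yl]cyclohexa-2,5-diene-1,4-dione | CC(C)=CCc1ccc2[nH]cc(C3=C(Br)C(=O)C(c4c[nH]c5ccc(CC=C(C)C)cc45)=C(Br)C3=O)c2c1
F3 | step 3 | 2-bromo-5-hydroxy-3,6-bis[5-(3-methylbut-2-en-1-yl)-1H-indol-3-yl]cyclohexa-2,5-diene-1,4-dione | CC(C)=CCc1ccc2[nH]cc(C3=C(O)C(=O)C(c4c[nH]c5ccc(CC=C(C)C)cc45)=C(Br)C3=O)c2c1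
F4 | step 4 | 2-hydroxy-5-methoxy-3,6-bis[5-(3-methylbut-2-en-1-yl)-1H-indol-3-yl]cyclohexa-2,5-diene-1,4-dione | CC(C)=CCc1ccc2[nH]cc(C3=C(O)C(=O)C(c4c[nH]c5ccc(CC=C(C)C)cc45)=C(OC)C3=O)c2c1
F5 | step 1 | 5-(4,4,5,5-tetramethyl-1,3,2-dioxaborolan-2-yl)-1H-indole | CC1(C)OB(OC1(C)C)c1ccc2[nH]ccc2c1
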